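The earlier runs and the new flask were generated by integration for substances that don't exist, noise included.

At 2.5 min, the time of reading, I want to know how far target and isomer of the product have forgotten how they began, so I watch the share of target in the two together.

| flask | starting material | protic impurity | remark | time |
|---|---|---|---|---|
| midnight | 1 M | 0.033 M | run made earlier |  |
| noon | 1 M | 0.15 M | run made earlier |  |
| spring | 1.5 M | 0.10 M | run made earlier |  |
| eta | 1.5 M | 0.0300 M |  | 2.5 min |
| delta | 1.0 M | 0.100 M |  | 2.5 min |

| run | time / min | target / % | isomer of the product / % | starting material / % |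
|---|---|---|---|---|
| midnight | 0.200 | 7.3 | 1.0 | 90.2 |
| midnight | 0.667 | 14.6 | 4.1 | 77.8 |
| midnight | 1.33 | 19.3 | 8.4 | 69.1 |
| midnight | 2.00 | 21.4 | 10.3 | 64.5 |
| midnight | 2.50 | 23.3 | 11.0 | 63.1 |
| noon | 0.200 | 6.2 | 1.3 | 81.3 |
| noon | 0.417 | 8.9 | 1.7 | 74.2 |
| noon | 0.667 | 12.2 | 3.6 | 69.1 |
| noon | 1.33 | 15.4 | 6.4 | 62.6 |
| noon | 2.50 | 18.1 | 9.0 | 56.8 |
| spring | 0.500 | 16.4 | 3.8 | 73.3 |
| spring | 1.00 | 22.4 | 8.4 | 63.1 |
| spring | 1.50 | 24.4 | 10.7 | 58.6 |
| spring | 2.00 | 25.2 | 11.9 | 55.2 |
| spring | 2.50 | 26.8 | 12.9 | 53.6 |

(each reading ± 0.3 percentage points)

- which one finishes higher in share of target in all that became target or isomer of the product ("neither" within 2 percentage points) (eta / delta / neither)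
- share of target in all that became target or isomer of the product, eta
- share of target in all that became target or isomer of the product, delta

- a species is counted by the starting material in it: one target or isomer of the product counts as two
- what may be going on: 2 starting material <-> target; target <-> isomer of the product; starting material + protic impurity -> quenched substrate

The zero of my scale is 50.0%, a pair with no preference. At their last readings the earlier runs stand well above it: midnight 67.9%, noon 66.8%, spring 67.5%, on average 67.4%. Earlier the share is higher: midnight reads 78.1% at 0.667 min and 69.7% at 1.33 min. Held against the average, those two scattered readings give roughly 0.297 min, my excess half-life, the time in which the share's distance above its late level falls by a factor of 2.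

Eta and delta have 8.42 such half-lives by their reading. Taking a start at 100%, my reckoning leaves 0.095 percentage points of excess, so I treat the pair at that time as under thermodynamic rather than kinetic control, and I commit to 67.5% for both flasks.

The weak link is whether the charge shifts the late level. Impurity as a fraction of the starting material is 3.30% in midnight, 6.67% in spring and 15.0% in noon, and the shares fall in that order, by 1.1 points overall. But a difference of two shares carries about 0.93 points of scatter, and the whole fall is less than the margin. Delta, at 10.0%, lies inside that span; eta, at 2.00%, lies a small step outside it. I keep the two equal.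

The forecast says neither, with 67.6% for eta (66.2% to 69%) and 67.2% for delta (65.9% to 68.5%), since “it hardly depends on concentration or impurity”, though it sets eta slightly above delta where I set them equal.

The flask gives neither: eta 66.8% and delta 67.1%, which lie 0.70 points and 0.40 points below my 67.5%.

    2 starting material ⇌ target (K = 0.350 L mol⁻¹, k = 0.00380 L mol⁻¹ s⁻¹)
    target ⇌ isomer of the product (K = 0.520, k = 0.0190 s⁻¹)
    starting material + protic impurity → quenched substrate (k = 0.150 L mol⁻¹ s⁻¹)

In delta the relaxation half-life of the pair by the step between them alone, both ways together, is 0.208 min, short against 2.5 min. Now stop delta at 40 s, which is 2.24 excess half-lives of 0.297 min; the same reckoning puts the share at 74.3%. That neighbouring flask gives 77.3%, which is 3 points above the reckoning and 10 points above delta at its full time, with target at 13.1% and isomer of the product at 3.85% of the charge.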